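Ring A of the target carries two neighbouring oxygens, the ring oxygen O1 on C7a and the phenol on C7, right beside the fusion carbon C3a. Both C–O bonds are disconnected at once: a C7–C7a aryne, released from a 2-bromo-3-fluorophenyl group, is attacked at C7a by the benzylic alkoxide (closing the dihydrofuran ring), and the C7–magnesium bond left behind is oxidised to the phenol through a borate. The precursor is the syn-aldol-derived (1R,2S)-2-(2-bromo-3-fluorophenyl)-1-(3,4-dimethoxyphenyl)propane-1,3-diol whose primary oxygen is blocked as a triisopropylsilyl ether, so that only the secondary oxygen can cyclise. The C5 acrylic acid is added afterwards by C–H borylation and an oxidative Heck reaction.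

Key step: step 5

Remark: locants follow 2,3-dihydro-1-benzofuran (O1, C2, C3, C3a, C4–C7, C7a); ring A is the benzo ring, ring B the dimethoxyphenyl ring; the target SMILES encodes the trans-(2R,3S) isomer with an E side chain.

Step 1
Reactants: 1 2-(2-bromo-3-fluorophenyl)acetic acid; 2 (R)-4-benzyl-1,3-oxazolidin-2-one
Product: 4 (4R)-4-benzyl-3-[(2-bromo-3-fluorophenyl)acetyl]-1,3-oxazolidin-2-one, via mixed pivalic anhydride 3 (not isolated)
Conditions: PivCl, Et3N, THF, −20 °C; then 2, LiCl, −20 °C → rt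
Reagents that add atoms: none
Why: N-acylation of the oxazolidinone through the mixed pivalic anhydride (LiCl-assisted) is routine for arylacetic acids and avoids the ketene formation that arylacetyl chlorides are prone to; no stereocentre is touched.

Step 2
Reactants: 4 (4R)-4-benzyl-3-[(2-bromo-3-fluorophenyl)acetyl]-1,3-oxazolidin-2-one; 5 3,4-dimethoxybenzaldehyde (veratraldehyde)
Product: 7 (4R)-4-benzyl-3-[(2R,3R)-2-(2-bromo-3-fluorophenyl)-3-(3,4-dimethoxyphenyl)-3-hydroxypropanoyl]-1,3-oxazolidin-2-one, via Z-dibutylboron enolate 6 (not isolated)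
Conditions: Bu2BOTf, iPr2NEt, CH2Cl2, 0 °C; then 5, −78 → 0 °C; pH 7 buffer, MeOH, H2O2, 0 °C
Reagents that add atoms: none
Why: Evans syn-aldol reaction, in which the Z-boron enolate adds through a closed Zimmerman–Traxler chair with the auxiliary carbonyl turned away from boron, so the (R)-benzyl group selects one enolate face and sets both new centres (2R,3R, syn), the pair that becomes C3 and C2 of the dihydrobenzofuran.

Step 3
Reactants: 7 (4R)-4-benzyl-3-[(2R,3R)-2-(2-bromo-3-fluorophenyl)-3-(3,4-dimethoxyphenyl)-3-hydroxypropanoyl]-1,3-oxazolidin-2-one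
Product: 8 (1R,2S)-2-(2-bromo-3-fluorophenyl)-1-(3,4-dimethoxyphenyl)propane-1,3-diol
Conditions: LiBH4, H2O (1 equiv), THF, 0 °C
Reagents that add atoms: none
Why: Reductive cleavage of the exocyclic imide carbonyl by LiBH4 releases the auxiliary at 0 °C without retro-aldol or epimerisation; the descriptor of the aryl-bearing carbon changes from R to S only because CH2OH ranks below the carbinol carbon.

Step 4
Reactants: 8 (1R,2S)-2-(2-bromo-3-fluorophenyl)-1-(3,4-dimethoxyphenyl)propane-1,3-diol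
Product: 9 (1R,2S)-2-(2-bromo-3-fluorophenyl)-1-(3,4-dimethoxyphenyl)-3-[(triisopropylsilyl)oxy]propan-1-ol
Conditions: TIPSCl, imidazole, DMF, 0 °C → rt
Reagents that add atoms: triisopropylsilyl chloride, CC(C)[Si](Cl)(C(C)C)C(C)C
Why: Selective silylation of the primary over the secondary benzylic hydroxyl; the bulky triisopropylsilyl group is chosen because both oxygens sit three atoms from ring A, so an O-to-O silyl shift in the alkoxide of step 5 (easy for smaller silyl groups) would let the wrong oxygen close a five-membered ring, and because it carries no aryl C–H that could interfere in step 7.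

Step 5
Reactants: 9 (1R,2S)-2-(2-bromo-3-fluorophenyl)-1-(3,4-dimethoxyphenyl)-3-[(triisopropylsilyl)oxy]propan-1-ol
Product: 14 (2R,3S)-2-(3,4-dimethoxyphenyl)-3-{[(triisopropylsilyl)oxy]methyl}-2,3-dihydro-1-benzofuran-7-ol, via aryl Grignard alkoxide 10 (not isolated), via aryne alkoxide 11 (not isolated), via C7-arylmagnesium chloride 12 (not isolated), via dimethyl arylboronate 13 (not isolated)
Conditions: iPrMgCl·LiCl (1.0 equiv), THF, −20 °C; iPrMgCl·LiCl (1.05 equiv), 0 °C; then 55 °C; B(OMe)3, −20 → 0 °C; NaOH aq, H2O2, 0 °C → rt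
Reagents that add atoms: hydrogen peroxide, OO
Why: Proposed new method: the first equivalent of iPrMgCl·LiCl forms the chloromagnesium alkoxide and the second performs a Br/Mg exchange at C7a (activated by the ortho fluorine and by chelation to the alkoxide) at a temperature where the 2-fluoroarylmagnesium is stable, so the exchange reagent is consumed before warming expels MgClF and releases the C7–C7a aryne. The tethered alkoxide then adds in the ring plane to C7a, a five-membered closure onto the aryne carbon next to C3a (formally 5-exo-dig), leaving the carbanion on C7 as an arylmagnesium held by the new O1; B(OMe)3 captures it and alkaline H2O2 turns the C–B bond into the C7 phenol by the usual 1,2-aryl shift to oxygen. The closest known reactions are base-induced aryne cyclisations of 2-(3-halophenyl)ethanols to 2,3-dihydrobenzofurans and additions of magnesium nucleophiles to arynes made from 2-halophenylmagnesium reagents followed by electrophilic trapping of the adduct. No stereocentre is formed: C2 and C3 come unchanged from the syn-aldol because neither the C2–O bond nor any bond at C3 is broken. Regioselectivity requires attack at C7a and not C7, which the three-atom tether enforces (attack at C7 would need a bridged ring), and chemoselectivity requires that only the secondary oxygen cyclises, which the non-migrating silyl ether on the primary oxygen secures.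

Step 6
Reactants: 14 (2R,3S)-2-(3,4-dimethoxyphenyl)-3-{[(triisopropylsilyl)oxy]methyl}-2,3-dihydro-1-benzofuran-7-ol
Product: 15 (2R,3S)-2-(3,4-dimethoxyphenyl)-7-[(triisopropylsilyl)oxy]-3-{[(triisopropylsilyl)oxy]methyl}-2,3-dihydro-1-benzofuran
Conditions: TIPSCl, imidazole, DMF, rt
Reagents that add atoms: triisopropylsilyl chloride, CC(C)[Si](Cl)(C(C)C)C(C)C
Why: Standard phenol silylation, which removes the acidic O–H before the borylation and adds steric shielding at C6.

Step 7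
Reactants: 15 (2R,3S)-2-(3,4-dimethoxyphenyl)-7-[(triisopropylsilyl)oxy]-3-{[(triisopropylsilyl)oxy]methyl}-2,3-dihydro-1-benzofuran
Product: 16 (2R,3S)-2-(3,4-dimethoxyphenyl)-5-(4,4,5,5-tetramethyl-1,3,2-dioxaborolan-2-yl)-7-[(triisopropylsilyl)oxy]-3-{[(triisopropylsilyl)oxy]methyl}-2,3-dihydro-1-benzofuran
Conditions: [Ir(cod)OMe]2 (1.5 mol%), dtbpy (3 mol%), B2pin2 (1.0 equiv), THF, 60 °C
Reagents that add atoms: bis(pinacolato)diboron, CC1(C)OB(OC1(C)C)B1OC(C)(C)C(C)(C)O1
Why: Iridium-catalysed aromatic C–H borylation is steered by sterics, and C5 is the only aromatic C–H in the molecule without an ortho substituent (C4 and C6 of ring A and every position of ring B have one or two), so boron should go there.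

Step 8
Reactants: 16 (2R,3S)-2-(3,4-dimethoxyphenyl)-5-(4,4,5,5-tetramethyl-1,3,2-dioxaborolan-2-yl)-7-[(triisopropylsilyl)oxy]-3-{[(triisopropylsilyl)oxy]methyl}-2,3-dihydro-1-benzofuran; 17 methyl acrylate
Product: 18 methyl (E)-3-[(2R,3S)-2-(3,4-dimethoxyphenyl)-7-[(triisopropylsilyl)oxy]-3-{[(triisopropylsilyl)oxy]methyl}-2,3-dihydro-1-benzofuran-5-yl]prop-2-enoate
Conditions: Pd(OAc)2 (10 mol%), 2,9-dimethyl-1,10-phenanthroline (12 mol%), O2 (1 atm), DMF, 50 °C
Reagents that add atoms: none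
Why: Oxidative (boron) Heck reaction, in which the aryl group passes from boron to divalent palladium, syn insertion of the acrylate and syn β-hydride elimination give the E-cinnamate, and O2 reoxidises the palladium hydride.

Step 9
Reactants: 18 methyl (E)-3-[(2R,3S)-2-(3,4-dimethoxyphenyl)-7-[(triisopropylsilyl)oxy]-3-{[(triisopropylsilyl)oxy]methyl}-2,3-dihydro-1-benzofuran-5-yl]prop-2-enoate
Product: 20 (E)-3-[(2R,3S)-2-(3,4-dimethoxyphenyl)-7-hydroxy-3-(hydroxymethyl)-2,3-dihydro-1-benzofuran-5-yl]prop-2-enoic acid, via desilylated methyl ester 19 (not isolated)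
Conditions: TBAF, THF, rt; then LiOH, H2O, rt; then 1 M HCl to pH 2
Reagents that add atoms: lithium hydroxide, [Li+].[OH-]
Why: Fluoride cleaves both silyl ethers and hydroxide then saponifies the methyl ester in the same flask; neither reagent touches the two stereocentres or the E-alkene, and acidification releases the acid.

Compound list
1 | 2-(2-bromo-3-fluorophenyl)acetic acid | OC(=O)Cc1cccc(F)c1Br | starting material
2 | (R)-4-benzyl-1,3-oxazolidin-2-one | O=C1N[C@H](Cc2ccccc2)CO1 | starting material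
3 | (2-bromo-3-fluorophenyl)acetic pivalic anhydride | CC(C)(C)C(=O)OC(=O)Cc1cccc(F)c1Br | intermediate (not isolated)
4 | (4R)-4-benzyl-3-[(2-bromo-3-fluorophenyl)acetyl]-1,3-oxazolidin-2-one | O=C(Cc1cccc(F)c1Br)N1[C@H](Cc2ccccc2)COC1=O | intermediate
5 | 3,4-dimethoxybenzaldehyde (veratraldehyde) | COc1ccc(C=O)cc1OC | starting material
6 | Z-dibutylboron enolate of 4 | CCCCB(CCCC)O/C(=C\c1cccc(F)c1Br)N1[C@H](Cc2ccccc2)COC1=O | intermediate (not isolated)
7 | (4R)-4-benzyl-3-[(2R,3R)-2-(2-bromo-3-fluorophenyl)-3-(3,4-dimethoxyphenyl)-3-hydroxypropanoyl]-1,3-oxazolidin-2-one | COc1ccc([C@@H]([C@H](C(=O)N2[C@H](Cc3ccccc3)COC2=O)c4cccc(F)c4Br)O)cc1OC | intermediate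
8 | (1R,2S)-2-(2-bromo-3-fluorophenyl)-1-(3,4-dimethoxyphenyl)propane-1,3-diol | COc1ccc([C@@H]([C@H](CO)c2cccc(F)c2Br)O)cc1OC | intermediate
9 | (1R,2S)-2-(2-bromo-3-fluorophenyl)-1-(3,4-dimethoxyphenyl)-3-[(triisopropylsilyl)oxy]propan-1-ol (key-step precursor) | COc1ccc([C@@H]([C@H](CO[Si](C(C)C)(C(C)C)C(C)C)c2cccc(F)c2Br)O)cc1OC | intermediate
10 | chloromagnesium (1R,2S)-2-[2-(chloromagnesio)-3-fluorophenyl]-1-(3,4-dimethoxyphenyl)-3-[(triisopropylsilyl)oxy]propan-1-olate | COc1ccc([C@@H]([C@H](CO[Si](C(C)C)(C(C)C)C(C)C)c2cccc(F)c2[Mg]Cl)O[Mg]Cl)cc1OC | intermediate (not isolated)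
11 | chloromagnesium (1R,2S)-2-(2,3-didehydrophenyl)-1-(3,4-dimethoxyphenyl)-3-[(triisopropylsilyl)oxy]propan-1-olate (C7–C7a aryne) | COc1ccc([C@@H]([C@H](CO[Si](C(C)C)(C(C)C)C(C)C)C2=CC=CC#C2)O[Mg]Cl)cc1OC | intermediate (not isolated)
12 | [(2R,3S)-2-(3,4-dimethoxyphenyl)-3-{[(triisopropylsilyl)oxy]methyl}-2,3-dihydro-1-benzofuran-7-yl]magnesium chloride | COc1ccc([C@@H]2Oc3c([Mg]Cl)cccc3[C@H]2CO[Si](C(C)C)(C(C)C)C(C)C)cc1OC | intermediate (not isolated)
13 | dimethyl [(2R,3S)-2-(3,4-dimethoxyphenyl)-3-{[(triisopropylsilyl)oxy]methyl}-2,3-dihydro-1-benzofuran-7-yl]boronate | COc1ccc([C@@H]2Oc3c(B(OC)OC)cccc3[C@H]2CO[Si](C(C)C)(C(C)C)C(C)C)cc1OC | intermediate (not isolated)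
14 | (2R,3S)-2-(3,4-dimethoxyphenyl)-3-{[(triisopropylsilyl)oxy]methyl}-2,3-dihydro-1-benzofuran-7-ol (key-step product) | COc1ccc([C@@H]2Oc3c(O)cccc3[C@H]2CO[Si](C(C)C)(C(C)C)C(C)C)cc1OC | intermediate
15 | (2R,3S)-2-(3,4-dimethoxyphenyl)-7-[(triisopropylsilyl)oxy]-3-{[(triisopropylsilyl)oxy]methyl}-2,3-dihydro-1-benzofuran | COc1ccc([C@@H]2Oc3c(O[Si](C(C)C)(C(C)C)C(C)C)cccc3[C@H]2CO[Si](C(C)C)(C(C)C)C(C)C)cc1OC | intermediate
16 | (2R,3S)-2-(3,4-dimethoxyphenyl)-5-(4,4,5,5-tetramethyl-1,3,2-dioxaborolan-2-yl)-7-[(triisopropylsilyl)oxy]-3-{[(triisopropylsilyl)oxy]methyl}-2,3-dihydro-1-benzofuran | COc1ccc([C@@H]2Oc3c(O[Si](C(C)C)(C(C)C)C(C)C)cc(B4OC(C)(C)C(C)(C)O4)cc3[C@H]2CO[Si](C(C)C)(C(C)C)C(C)C)cc1OC | intermediate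
17 | methyl acrylate | C=CC(=O)OC | starting material
18 | methyl (E)-3-[(2R,3S)-2-(3,4-dimethoxyphenyl)-7-[(triisopropylsilyl)oxy]-3-{[(triisopropylsilyl)oxy]methyl}-2,3-dihydro-1-benzofuran-5-yl]prop-2-enoate | COc1ccc([C@@H]2Oc3c(O[Si](C(C)C)(C(C)C)C(C)C)cc(/C=C/C(=O)OC)cc3[C@H]2CO[Si](C(C)C)(C(C)C)C(C)C)cc1OC | intermediate
19 | methyl (E)-3-[(2R,3S)-2-(3,4-dimethoxyphenyl)-7-hydroxy-3-(hydroxymethyl)-2,3-dihydro-1-benzofuran-5-yl]prop-2-enoate | COc1ccc([C@@H]2Oc3c(O)cc(/C=C/C(=O)OC)cc3[C@H]2CO)cc1OC | intermediate (not isolated)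
20 | (E)-3-[(2R,3S)-2-(3,4-dimethoxyphenyl)-7-hydroxy-3-(hydroxymethyl)-2,3-dihydro-1-benzofuran-5-yl]prop-2-enoic acid | COc1ccc([C@@H]2Oc3c(O)cc(/C=C/C(=O)O)cc3[C@H]2CO)cc1OC | target

Total step count: 9. Longest linear sequence: 9 steps (1 to 20).

Steps most likely to fail

Step 5. The magnesium alkoxide may add to the aryne too slowly, so that capture by isopropylmagnesium species or by a second substrate molecule competes, and the C7–magnesium bond may be protonated before the borate forms. The fallback uses known chemistry only, sets out from 2 and 5 and comes back at 14. The C7 oxygen is brought in as a benzyl ether and the ring is closed by a copper-catalysed Ullmann etherification. 2-[3-(Benzyloxy)-2-bromophenyl]acetic acid F1 is taken through the operations of steps 1 to 4. Acylation of 2 should give (4R)-4-benzyl-3-{[3-(benzyloxy)-2-bromophenyl]acetyl}-1,3-oxazolidin-2-one F2. The boron aldol with 5 should give (4R)-4-benzyl-3-[(2R,3R)-2-[3-(benzyloxy)-2-bromophenyl]-3-(3,4-dimethoxyphenyl)-3-hydroxypropanoyl]-1,3-oxazolidin-2-one F3. LiBH4 should give (1R,2S)-2-[3-(benzyloxy)-2-bromophenyl]-1-(3,4-dimethoxyphenyl)propane-1,3-diol F4, and TIPSCl should give (1R,2S)-2-[3-(benzyloxy)-2-bromophenyl]-1-(3,4-dimethoxyphenyl)-3-[(triisopropylsilyl)oxy]propan-1-ol F5. Intramolecular C–O coupling of the secondary alcohol with the aryl bromide (CuI, 3,4,7,8-tetramethyl-1,10-phenanthroline, Cs2CO3, toluene, 110 °C) breaks no bond at either stereocentre and should give (2R,3S)-7-(benzyloxy)-2-(3,4-dimethoxyphenyl)-3-{[(triisopropylsilyl)oxy]methyl}-2,3-dihydro-1-benzofuran F6. Hydrogenolysis (H2 1 atm, Pd/C, EtOAc, rt) then frees the phenol 14.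

Step 8. Transfer of the aryl group from the pinacol boronate to divalent palladium may be slow, so that protodeboronation and oxidative homocoupling take over. The fallback sets out from 16 and comes back at 18. It is a Suzuki–Miyaura coupling of 16 with methyl (E)-3-bromoacrylate (Pd(dppf)Cl2, K3PO4, dioxane/H2O, 60 °C), a zerovalent-palladium cross-coupling in which base activates the boronate and the alkene geometry is brought in by the vinyl bromide. It makes no new compound (F0).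

Step 7. Site selectivity may erode if the catalyst is pushed to full conversion, through borylation next to a methoxy group on ring B or a second borylation. The fallback sets out from 2 and 5 and comes back at 18. Site control is moved from the catalyst to a chlorine carried from the start: 2-(2-bromo-5-chloro-3-fluorophenyl)acetic acid F7 (a custom building block, which is why this is not the main line) is put through steps 1 to 6 unchanged. These should give in turn:
- (4R)-4-benzyl-3-[(2-bromo-5-chloro-3-fluorophenyl)acetyl]-1,3-oxazolidin-2-one F8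
- (4R)-4-benzyl-3-[(2R,3R)-2-(2-bromo-5-chloro-3-fluorophenyl)-3-(3,4-dimethoxyphenyl)-3-hydroxypropanoyl]-1,3-oxazolidin-2-one F9
- (1R,2S)-2-(2-bromo-5-chloro-3-fluorophenyl)-1-(3,4-dimethoxyphenyl)propane-1,3-diol F10
- (1R,2S)-2-(2-bromo-5-chloro-3-fluorophenyl)-1-(3,4-dimethoxyphenyl)-3-[(triisopropylsilyl)oxy]propan-1-ol F11
- (2R,3S)-5-chloro-2-(3,4-dimethoxyphenyl)-3-{[(triisopropylsilyl)oxy]methyl}-2,3-dihydro-1-benzofuran-7-ol F12 (the chloride is inert to iPrMgCl·LiCl)
- (2R,3S)-5-chloro-2-(3,4-dimethoxyphenyl)-7-[(triisopropylsilyl)oxy]-3-{[(triisopropylsilyl)oxy]methyl}-2,3-dihydro-1-benzofuran F13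

A Mizoroki–Heck reaction of the aryl chloride with methyl acrylate 17 (Pd[P(tBu)3]2, Cy2NMe, dioxane, 110 °C) then gives 18.

Further compounds
F1 | step 5 | 2-[3-(benzyloxy)-2-bromophenyl]acetic acid | OC(=O)Cc1cccc(OCc2ccccc2)c1Br
F2 | step 5 | (4R)-4-benzyl-3-{[3-(benzyloxy)-2-bromophenyl]acetyl}-1,3-oxazolidin-2-one | O=C(Cc1cccc(OCc2ccccc2)c1Br)N1[C@H](Cc2ccccc2)COC1=O
F3 | step 5 | (4R)-4-benzyl-3-[(2R,3R)-2-[3-(benzyloxy)-2-bromophenyl]-3-(3,4-dimethoxyphenyl)-3-hydroxypropanoyl]-1,3-oxazolidin-2-one | COc1ccc([C@@H]([C@H](C(=O)N2[C@H](Cc3ccccc3)COC2=O)c4cccc(OCc5ccccc5)c4Br)O)cc1OC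
F4 | step 5 | (1R,2S)-2-[3-(benzyloxy)-2-bromophenyl]-1-(3,4-dimethoxyphenyl)propane-1,3-diol | COc1ccc([C@@H]([C@H](CO)c2cccc(OCc3ccccc3)c2Br)O)cc1OC
F5 | step 5 | (1R,2S)-2-[3-(benzyloxy)-2-bromophenyl]-1-(3,4-dimethoxyphenyl)-3-[(triisopropylsilyl)oxy]propan-1-ol | COc1ccc([C@@H]([C@H](CO[Si](C(C)C)(C(C)C)C(C)C)c2cccc(OCc3ccccc3)c2Br)O)cc1OC
F6 | step 5 | (2R,3S)-7-(benzyloxy)-2-(3,4-dimethoxyphenyl)-3-{[(triisopropylsilyl)oxy]methyl}-2,3-dihydro-1-benzofuran | COc1ccc([C@@H]2Oc3c(OCc4ccccc4)cccc3[C@H]2CO[Si](C(C)C)(C(C)C)C(C)C)cc1OC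
F0 | step 8 | none | none
F7 | step 7 | 2-(2-bromo-5-chloro-3-fluorophenyl)acetic acid | OC(=O)Cc1cc(Cl)cc(F)c1Br
F8 | step 7 | (4R)-4-benzyl-3-[(2-bromo-5-chloro-3-fluorophenyl)acetyl]-1,3-oxazolidin-2-one | O=C(Cc1cc(Cl)cc(F)c1Br)N1[C@H](Cc2ccccc2)COC1=O
F9 | step 7 | (4R)-4-benzyl-3-[(2R,3R)-2-(2-bromo-5-chloro-3-fluorophenyl)-3-(3,4-dimethoxyphenyl)-3-hydroxypropanoyl]-1,3-oxazolidin-2-one | COc1ccc([C@@H]([C@H](C(=O)N2[C@H](Cc3ccccc3)COC2=O)c4cc(Cl)cc(F)c4Br)O)cc1OC
F10 | step 7 | (1R,2S)-2-(2-bromo-5-chloro-3-fluorophenyl)-1-(3,4-dimethoxyphenyl)propane-1,3-diol | COc1ccc([C@@H]([C@H](CO)c2cc(Cl)cc(F)c2Br)O)cc1OC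
F11 | step 7 | (1R,2S)-2-(2-bromo-5-chloro-3-fluorophenyl)-1-(3,4-dimethoxyphenyl)-3-[(triisopropylsilyl)oxy]propan-1-ol | COc1ccc([C@@H]([C@H](CO[Si](C(C)C)(C(C)C)C(C)C)c2cc(Cl)cc(F)c2Br)O)cc1OC
F12 | step 7 | (2R,3S)-5-chloro-2-(3,4-dimethoxyphenyl)-3-{[(triisopropylsilyl)oxy]methyl}-2,3-dihydro-1-benzofuran-7-ol | COc1ccc([C@@H]2Oc3c(O)cc(Cl)cc3[C@H]2CO[Si](C(C)C)(C(C)C)C(C)C)cc1OC
F13 | step 7 | (2R,3S)-5-chloro-2-(3,4-dimethoxyphenyl)-7-[(triisopropylsilyl)oxy]-3-{[(triisopropylsilyl)oxy]methyl}-2,3-dihydro-1-benzofuran | COc1ccc([C@@H]2Oc3c(O[Si](C(C)C)(C(C)C)C(C)C)cc(Cl)cc3[C@H]2CO[Si](C(C)C)(C(C)C)C(C)C)cc1OC
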